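The O-bearing methine C1 of the cyclopentane sits next to the spiro carbon C5, and C5 carries the vinylic carbon C6 of the cyclohexene: the imprint of a 1,2-vinyl shift. The cyclohexene (C5–C10) is therefore drawn from the seven-membered ring of a cis-hydroazulene chroman, 14, assembled by hetero-Diels–Alder union of a guaia-4,6-diene (six steps from (R)-pulegone) with the o-quinone methide of diformylphloroglucinol and isovaleraldehyde. Acid ionises the tertiary allylic C1–O bond; hydride moves from C5 to C1, C6 moves from C1 to C5 through a cyclopropylcarbinyl cation, and the phenol recloses on C1. One isomerisation contracts the ring and sets the spiro and O–CH centres.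

Key step: step 8

Remark on labels: C1–C10 are the ring atoms of the spiro[4.5]decene part of 17 (C1 O–CH, C2 C–CH3, C5 spiro, C6=C7 with isopropyl on C7, C10 CH–CH3). C1′ is the benzylic carbon. The labels stay with the atoms in all earlier compounds. Ring A is the five-membered ring, and "top face" is the face of ring A that carries H-5 in 10.

Assumption: 2,4,6-trihydroxybenzene-1,3-dicarbaldehyde (11) is taken as a catalogue compound.

Step 1
Reactants: 1 (R)-(+)-pulegone
Product: 2 triethyl{[(5R)-5-methyl-2-(propan-2-yl)cyclohex-1-en-1-yl]oxy}silane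
Conditions: Et3SiH, RhCl(PPh3)3 (1 mol %), THF, 50 °C
Reagents that add atoms: triethylsilane, CC[SiH](CC)CC
Why: Rhodium-catalysed 1,4-hydrosilylation of the s-cis enone should give the tetrasubstituted silyl enol ether (C1=C7) regiospecifically, with no new stereocentre and the C10 methyl centre of pulegone untouched.

Step 2
Reactants: 2 triethylsilyl enol ether
Product: 3 triethyl{[(3R)-3-methyl-6-(propan-2-yl)bicyclo[4.1.0]heptan-1-yl]oxy}silane (both cyclopropane diastereomers)
Conditions: Et2Zn, CH2I2, CH2Cl2, 0 °C to rt
Reagents that add atoms: diiodomethane, ICI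
Why: Simmons–Smith cyclopropanation (Furukawa variant) of the electron-rich enol ether brings in the future C6, and facial control is not needed because both cyclopropane diastereomers converge in step 3.

Step 3
Reactants: 3 siloxycyclopropane
Product: 5 (6R)-6-methyl-3-(propan-2-yl)cyclohept-2-en-1-one, via β-chloro ketone 4 (not isolated)
Conditions: FeCl3, DMF, 0 °C to rt; then NaOAc, MeOH, reflux
Reagents that add atoms: none
Why: Ito–Saegusa one-carbon ring expansion, in which FeCl3 oxidises the siloxycyclopropane, β-scission of the internal C1–C7 bond gives the ring-enlarged tertiary C7 radical that takes up chlorine (4), and acetate-induced E1cB loss of HCl gives the conjugated cycloheptenone, erasing both cyclopropane stereocentres and leaving C10 untouched.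

Step 4
Reactants: 5 cycloheptenone; 6 1,3-dichlorobut-2-ene (E/Z mixture)
Product: 8 (6R,7S)-7-(3-chlorobut-2-en-1-yl)-6-methyl-3-(propan-2-yl)cyclohept-2-en-1-one, via lithium dienolate 7 (not isolated)
Conditions: LiN(iPr)2, THF, −78 °C; then 6, DMPU, −78 to 0 °C
Reagents that add atoms: 1,3-dichlorobut-2-ene (6), CC(Cl)=CCCl
Why: Kinetic α′-deprotonation and SN2 allylation of the cross-conjugated dienolate (first half of a Wichterle sequence) should place the C4 chain on C5 trans to the neighbouring C10 methyl group, because the electrophile approaches anti to it and the centre can in any case epimerise to this more stable arrangement.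

Step 5
Reactants: 8 vinyl chloride
Product: 9 (6R,7S)-6-methyl-7-(3-oxobutyl)-3-(propan-2-yl)cyclohept-2-en-1-one
Conditions: H2SO4 (90 %), 0 °C; then ice–water
Reagents that add atoms: water, O
Why: Wichterle hydrolysis, in which protonation of the vinyl chloride gives an α-chloro carbocation that water turns into the methyl ketone (C2), while the enone is only protonated reversibly and C5 keeps its thermodynamic trans arrangement.

Step 6
Reactants: 9 1,5-diketone
Product: 10 (3aS,4R)-1,4-dimethyl-7-(propan-2-yl)-2,3,3a,4,5,6-hexahydroazulene [(1S,10R)-guaia-4,6-diene in guaiane numbering]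
Conditions: TiCl3(DME)1.5, Zn–Cu couple, DME, reflux, slow addition
Reagents that add atoms: none
Why: Intramolecular McMurry coupling of the 1,5-diketone closes ring A by low-valent-titanium pinacol coupling and deoxygenation to the tetrasubstituted C1=C2 bond, the five-ring closure outrunning intermolecular coupling under slow addition and leaving C5 and C10 untouched.

Step 7
Reactants: 10 guaia-4,6-diene; 11 2,4,6-trihydroxybenzene-1,3-dicarbaldehyde; 12 3-methylbutanal
Product: 14 guai-6-ene-fused 6,8-diformyl-5,7-dihydroxy-4-isobutylchroman (C1′ R; C1 R; C2 S; C5 S; C10 R), via o-quinone methide 13 (not isolated)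
Conditions: NaOAc, AcOH, 80 °C
Reagents that add atoms: 2,4,6-trihydroxybenzene-1,3-dicarbaldehyde (11), O=Cc1c(O)c(C=O)c(O)cc1O; 3-methylbutanal (12), CC(C)CC=O
Why: Knoevenagel condensation gives the E-configured o-quinone methide 13, whose inverse-electron-demand hetero-Diels–Alder reaction with the transoid diene should bond C1′ to C2 (methyl-bearing terminus, less hindered than isopropyl-bearing C7) and O to C1 (the site of a doubly tertiary allyl cation), on the top face beside the small H-5 so that the hydroazulene stays cis-fused (sets C1 and C2), with ring A endo and the isopropyl-bearing ring exo (sets C1′).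

Step 8
Reactants: 14 hydroazulene chroman
Product: 17 target CNP0121396.1 (C1′ R; C1 R; C2 S; C5 R; C10 R), via allyl cation 15 (not isolated), via cyclopropylcarbinyl cation 16 (not isolated)
Conditions: MsOH (10 mol %), (CF3)2CHOH–CH2Cl2, 0 to 40 °C
Reagents that add atoms: none
Why: Proposed new method: protonation of the chroman oxygen and heterolysis of the tertiary, allylic C1–O bond should give the tetraalkyl allyl cation 15 with the phenol still tethered through C1′–C2; the C5–H bond, parallel to the empty orbital, then shifts suprafacially to the top face of C1 while the C6=C7 π bond bridges to the bottom face of C5, giving the tertiary cyclopropylcarbinyl cation 16, and the phenol opens its C1–C6 bond from the top face. The closest known reaction types are the homoallyl/cyclopropylcarbinyl (i-steroid) cation rearrangement, the Julia-type opening of cyclopropylcarbinyl cations by a nucleophile and the Wagner–Meerwein hydride shifts of acid-treated terpenes, which have not been combined on an allylic chroman ether. The net 1,2-shift of C6 from C1 to C5 expels C1 from the seven-membered ring (C1, C6, C7, C8, C9, C10, C5) and leaves the six-membered ring C5–C10; the transient cyclopropane forms 3-exo-trig and the dihydropyran recloses 6-exo-tet. C5 is set because C6 can only arrive anti to the departing hydride, so the configuration installed at C5 in step 4 is relayed with inversion, and C1 is set because oxygen attacks anti to the leaving C6, which puts O cis to C1′ and H-1 cis to the C2 methyl group. The step needs this exit to win over proton loss, retro-cycloaddition and capture at C5 or C7: those paths are reversible or would need seven- or eight-membered rings, whereas 17 is a secondary, non-allylic ether that cannot re-ionise and should therefore collect the material.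

Compound list
1 | (R)-(+)-pulegone | C[C@@H]1CCC(=C(C)C)C(=O)C1 | starting material
2 | triethyl{[(5R)-5-methyl-2-(propan-2-yl)cyclohex-1-en-1-yl]oxy}silane | C[C@@H]1CCC(C(C)C)=C(O[Si](CC)(CC)CC)C1 | intermediate
3 | triethyl{[(3R)-3-methyl-6-(propan-2-yl)bicyclo[4.1.0]heptan-1-yl]oxy}silane, both cyclopropane diastereomers | C[C@@H]1CCC2(C(C)C)CC2(O[Si](CC)(CC)CC)C1 | intermediate
4 | (6R)-3-chloro-6-methyl-3-(propan-2-yl)cycloheptan-1-one, C3 epimers, not isolated | C[C@@H]1CCC(Cl)(C(C)C)CC(=O)C1 | intermediate
5 | (6R)-6-methyl-3-(propan-2-yl)cyclohept-2-en-1-one | C[C@@H]1CCC(C(C)C)=CC(=O)C1 | intermediate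
6 | 1,3-dichlorobut-2-ene, E/Z mixture | CC(Cl)=CCCl | starting material
7 | lithium (6R)-6-methyl-3-(propan-2-yl)cyclohepta-2,7-dien-1-olate, not isolated | C[C@@H]1CCC(C(C)C)=CC([O-])=C1.[Li+] | intermediate
8 | (6R,7S)-7-(3-chlorobut-2-en-1-yl)-6-methyl-3-(propan-2-yl)cyclohept-2-en-1-one, E/Z mixture at the vinyl chloride | C[C@@H]1CCC(C(C)C)=CC(=O)[C@H]1CC=C(C)Cl | intermediate
9 | (6R,7S)-6-methyl-7-(3-oxobutyl)-3-(propan-2-yl)cyclohept-2-en-1-one | C[C@@H]1CCC(C(C)C)=CC(=O)[C@H]1CCC(C)=O | intermediate
10 | (3aS,4R)-1,4-dimethyl-7-(propan-2-yl)-2,3,3a,4,5,6-hexahydroazulene | C[C@@H]1CCC(C(C)C)=CC2=C(C)CC[C@@H]12 | intermediate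
11 | 2,4,6-trihydroxybenzene-1,3-dicarbaldehyde | O=Cc1c(O)c(C=O)c(O)cc1O | starting material
12 | 3-methylbutanal | CC(C)CC=O | starting material
13 | (E)-o-quinone methide, 2,4-dihydroxy-5-(3-methylbutylidene)-6-oxocyclohexa-1,3-diene-1,3-dicarbaldehyde, not isolated | CC(C)C/C=C1/C(=O)C(C=O)=C(O)C(C=O)=C1O | intermediate
14 | hetero-Diels–Alder adduct: chroman with O on C1 and C1′ on C2 of the cis-fused guai-6-ene; O, C1′ and H-5 on the top face | CC(C)C[C@H]1c2c(O)c(C=O)c(O)c(C=O)c2O[C@@]23C=C(C(C)C)CC[C@@H](C)[C@@H]2CC[C@]31C | intermediate
15 | allyl cation (C1–C6–C7) with free tethered phenol, not isolated | CC(C)C[C@@H](c1c(O)c(C=O)c(O)c(C=O)c1O)[C@]1(C)CC[C@@H]2[C+]1C=C(C(C)C)CC[C@H]2C | intermediate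
16 | cyclopropylcarbinyl cation (cyclopropane C1–C5–C6, charge on C7), not isolated | CC(C)C[C@@H](c1c(O)c(C=O)c(O)c(C=O)c1O)[C@]1(C)CC[C@]23[C@H]1[C@H]2[C+](C(C)C)CC[C@H]3C | intermediate
17 | CNP0121396.1 | CC(C)C[C@H]1c2c(O)c(C=O)c(O)c(C=O)c2O[C@@H]2[C@@]1(C)CC[C@@]21C=C(C(C)C)CC[C@H]1C | target

Total step count: 8. Longest linear sequence: 8 steps (1 to 17).

Steps most likely to fail

Step 8. The hydride shift may be outrun in three ways. The allyl cation may lose a proton. Retro-cycloaddition may be followed by irreversible tautomerisation of the quinone methide. A further hydride shift from C10 may erode that centre.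

The fallback moves the ring contraction to the terpene stage and uses known reactions only. It sets out from 5 and comes back at 17.
- Trifluoroacetylation of the kinetic enolate of 5 (LiN(SiMe3)2, CF3CO2CH2CF3, THF, −78 °C) gives the α′-trifluoroacetyl enone F1.
- Detrifluoroacetylative diazo transfer (MsN3, Et3N, MeCN) gives the α′-diazo enone F2.
- Photochemical Wolff rearrangement in methanol, in which the alkenyl carbon C6 migrates to C5, contracts the seven-membered ring to the cyclohexene and gives the methyl cyclohexenecarboxylate F3, whose ester carbon is C1.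
- Alkylation of its dienolate at C5 (LiN(iPr)2, DMPU, 1-bromobut-2-yne), anti to the C10 methyl group, gives the quaternary ester F4.
- iBu2AlH at −78 °C gives the 4-alkynal F5.
- Rhodium-catalysed intramolecular trans-hydroacylation ([Rh(dppe)]2(BF4)2, acetone, 100 °C) gives the spiro cyclopentenone F6.
- 1,4-Hydrosilylation (Et3SiH, RhCl(PPh3)3) gives the silyl enol ether F7.
- Hetero-Diels–Alder reaction of F7 with quinone methide 13, made from 11 and 12 with ethylenediammonium diacetate in MeCN over molecular sieves, has to take the enol-ether face syn to C10. This face is probably the more hindered one, so poor facial selectivity is the main weakness of the fallback. After separation of diastereomers it gives the silyl ketal F8.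
- Ionic reduction (Et3SiH, BF3·OEt2, CH2Cl2, −78 °C) delivers hydride to C1 cis to the C2 methyl group and comes back at 17.

Step 7. The quinone methide may tautomerise to the styrene or oligomerise faster than the hindered tetrasubstituted alkene traps it. Hot acetic acid may isomerise the diene. Facial or endo selectivity may be poor.

The fallback separates the making of the quinone methide from its use. It sets out from 11 and comes back at 14. Condensation of 11 with 12 in ethanol (ethylenediammonium diacetate) traps 13 as the isolable benzylic ethyl ether F9. F9 is then ionised in the presence of 10 under aprotic conditions (Sc(OTf)3 cat., CH2Cl2, −40 °C). In this way 13 is released slowly at low temperature beside an excess of the diene and gives 14.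

Step 6. Low-valent titanium may stop at the pinacol stage or reduce the enone in a conjugate sense.

The fallback forms the C1=C2 bond by olefin metathesis instead of carbonyl coupling. It sets out from 9 and comes back at 10. Double Wittig methylenation (Ph3P=CH2, THF) gives the bis-methylidene triene F10. Ring-closing metathesis (second-generation Hoveyda–Grubbs catalyst, toluene, 80 °C) then closes the tetrasubstituted five-ring alkene and gives 10.

Further compounds
F1 | step 8 | (6R)-6-methyl-3-(propan-2-yl)-7-(trifluoroacetyl)cyclohept-2-en-1-one | C[C@@H]1CCC(C(C)C)=CC(=O)C1C(=O)C(F)(F)F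
F2 | step 8 | (6R)-7-diazo-6-methyl-3-(propan-2-yl)cyclohept-2-en-1-one | C[C@@H]1CCC(C(C)C)=CC(=O)C1=[N+]=[N-]
F3 | step 8 | methyl (6R)-6-methyl-3-(propan-2-yl)cyclohex-2-ene-1-carboxylate, C1 epimers | C[C@@H]1CCC(C(C)C)=CC1C(=O)OC
F4 | step 8 | methyl (1R,6R)-1-(but-2-yn-1-yl)-6-methyl-3-(propan-2-yl)cyclohex-2-ene-1-carboxylate | C[C@@H]1CCC(C(C)C)=C[C@]1(CC#CC)C(=O)OC
F5 | step 8 | (1R,6R)-1-(but-2-yn-1-yl)-6-methyl-3-(propan-2-yl)cyclohex-2-ene-1-carbaldehyde | C[C@@H]1CCC(C(C)C)=C[C@]1(CC#CC)C=O
F6 | step 8 | (5R,10R)-2,10-dimethyl-7-(propan-2-yl)spiro[4.5]deca-2,6-dien-1-one | C[C@@H]1CCC(C(C)C)=C[C@@]12CC=C(C)C2=O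
F7 | step 8 | triethyl{[(5R,10R)-2,10-dimethyl-7-(propan-2-yl)spiro[4.5]deca-1,6-dien-1-yl]oxy}silane | C[C@@H]1CCC(C(C)C)=C[C@@]12CCC(C)=C2O[Si](CC)(CC)CC
F8 | step 8 | C1-triethylsiloxy derivative of 17 (silyl ketal) | CC(C)C[C@H]1c2c(O)c(C=O)c(O)c(C=O)c2O[C@]2(O[Si](CC)(CC)CC)[C@@]1(C)CC[C@@]21C=C(C(C)C)CC[C@H]1C
F9 | step 7 | 5-(1-ethoxy-3-methylbutyl)-2,4,6-trihydroxybenzene-1,3-dicarbaldehyde, racemic | CCOC(CC(C)C)c1c(O)c(C=O)c(O)c(C=O)c1O
F10 | step 6 | (6R,7S)-6-methyl-1-methylidene-7-(3-methylbut-3-en-1-yl)-3-(propan-2-yl)cyclohept-2-ene | C[C@@H]1CCC(C(C)C)=CC(=C)[C@H]1CCC(C)=C
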